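**Retrosynthetic overview**
1. The strategy rests on ring B, the tetrahydrofuran C7'–O–C9–C8–C8' that holds the endo syringyl carbon C7' next to ring-fusion carbon C8' of the cis-fused 3,7-dioxabicyclo[3.3.0]octane. Its C7'–C8' bond is cut back to α-diazo lactone 24 (dirhodium carbenoid 1,5 C–H insertion into a syringylmethyl ether).
2. Ring A (C7–O–C9'–C8'–C8, exo guaiacyl at C7) is carried through the insertion as a trans γ-lactone, then opened with LiAlH4 and re-closed as the ether by SN2 at C9' before global desilylation.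
3. 24 comes from hydroxymethyl lactone 9 and benzylic trichloroacetimidate 21 (C9–O–C7' ether), followed by diazo transfer at C8'.
4. 9 (C7, C8) comes from an Evans syn aldol–lactonisation of a succinate imide with silylated vanillin; 21 (threo C7'', C8'') comes from an Evans syn glycolate aldol with silylated syringaldehyde.
5. Ring order: ring A as lactone (step 3), ring B (step 16), ring A re-formed as tetrahydrofuran (step 18).

Key step: step 16

Remark: lignan numbering is used (guaiacyl unit C7–C9, syringyl unit C7'–C9', side chain C7''–C9''); the target is read as 7R,8S,7'S,8'S,7''R,8''R with exo guaiacyl, endo syringyl and a threo side chain, and both phenols are carried as triisopropylsilyl ethers and both side-chain alcohols as tert-butyldimethylsilyl ethers.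
Abbreviations in names: G = 3-methoxy-4-(triisopropylsilyloxy)phenyl; Syr* = 3,5-dimethoxy-4-{[(1R,2R)-1,3-bis(tert-butyldimethylsilyloxy)-1-[3,5-dimethoxy-4-(triisopropylsilyloxy)phenyl]propan-2-yl]oxy}phenyl.

**Route**

Step 1
Reactants: 1 vanillin
Product: 2 3-methoxy-4-(triisopropylsilyloxy)benzaldehyde
Conditions: TIPSCl, imidazole, DMF, rt
Reagents that add atoms: triisopropylsilyl chloride CC(C)[Si](Cl)(C(C)C)C(C)C
Why: Imidazole-promoted silylation of the phenol (silyl ether protection) leaves the aldehyde untouched and gives a base-tolerant aryl silyl ether.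

Step 2
Reactants: 3 (R)-4-benzyl-2-oxazolidinone; 4 methyl 4-chloro-4-oxobutanoate
Product: 5 methyl 4-[(R)-4-benzyl-2-oxooxazolidin-3-yl]-4-oxobutanoate
Conditions: n-BuLi, THF, −78 °C; then 4, −78 → 0 °C
Reagents that add atoms: none
Why: N-acylation of the lithiated oxazolidinone occurs at the acid chloride, which is far more electrophilic than the methyl ester.

Step 3
Reactants: 5 methyl 4-[(R)-4-benzyl-2-oxooxazolidin-3-yl]-4-oxobutanoate; 2 3-methoxy-4-(triisopropylsilyloxy)benzaldehyde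
Product: 7 trans lactone imide (R)-4-benzyl-3-[(2R,3R)-2-G-5-oxotetrahydrofuran-3-carbonyl]oxazolidin-2-one, via syn-aldol hydroxy ester 6 (not isolated)
Conditions: Bu2BOTf, i-Pr2NEt, CH2Cl2, 0 °C; 2, −78 → 20 °C; pH 7 buffer, MeOH, H2O2; crude with PPTS (cat.), CH2Cl2, rt
Reagents that add atoms: none
Why: Evans syn aldol through the Z dibutylboron enolate of the imide and a Zimmerman–Traxler chair, in which the aldehyde approaches the enolate face away from the benzyl group of the (R)-auxiliary, should set C8 and C7 (3R,4R in 6), and the syn aldolate then closes onto the methyl ester (tandem aldol–lactonisation) to give the trans-4,5-disubstituted lactone.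

Step 4
Reactants: 7 trans lactone imide
Product: 8 (2R,3R)-2-G-5-oxotetrahydrofuran-3-carboxylic acid
Conditions: LiOH, H2O2, THF/H2O, 0 °C; Na2SO3; 1 M HCl to pH 3
Reagents that add atoms: hydrogen peroxide OO (as LiOOH, supplies the carboxyl OH oxygen)
Why: Hydroperoxide attacks the exocyclic imide carbonyl selectively (LiOOH auxiliary cleavage), any lactone opened by hydroxide re-closes on acidification, and the hindered aryl silyl ether should survive the short cold treatment.

Step 5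
Reactants: 8 (2R,3R)-2-G-5-oxotetrahydrofuran-3-carboxylic acid
Product: 9 (4S,5R)-4-(hydroxymethyl)-5-G-dihydrofuran-2(3H)-one
Conditions: BH3·SMe2, THF, 0 °C → rt; MeOH
Reagents that add atoms: none
Why: Borane reduces the free carboxylic acid through its acyloxyborane much faster than the lactone, and the non-basic medium prevents migration of the lactone onto the new primary hydroxyl.

Step 6
Reactants: 10 syringaldehyde
Product: 11 3,5-dimethoxy-4-(triisopropylsilyloxy)benzaldehyde
Conditions: TIPSCl, imidazole, DMF, 50 °C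
Reagents that add atoms: triisopropylsilyl chloride CC(C)[Si](Cl)(C(C)C)C(C)C
Why: The same phenol silylation as in step 1, with mild heating for the 2,6-disubstituted phenol.

Step 7
Reactants: 12 (S)-4-benzyl-2-oxazolidinone; 13 bromoacetyl bromide
Product: 14 (S)-4-benzyl-3-(2-bromoacetyl)oxazolidin-2-one
Conditions: n-BuLi, THF, −78 °C; then 13, −78 °C
Reagents that add atoms: none
Why: N-acylation of the lithiated oxazolidinone occurs at the acyl bromide, which reacts far faster than the alkyl bromide at −78 °C.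

Step 8
Reactants: 15 methyl syringate (methyl 4-hydroxy-3,5-dimethoxybenzoate); 14 (S)-4-benzyl-3-(2-bromoacetyl)oxazolidin-2-one
Product: 16 methyl 4-{2-[(S)-4-benzyl-2-oxooxazolidin-3-yl]-2-oxoethoxy}-3,5-dimethoxybenzoate
Conditions: K2CO3, acetone, rt
Reagents that add atoms: none
Why: Williamson ether synthesis by SN2 displacement of the activated α-bromo imide, in which the weak carbonate base and the stabilised, hindered phenoxide should not cleave the imide.

Step 9
Reactants: 16 aryloxyacetyl imide; 11 3,5-dimethoxy-4-(triisopropylsilyloxy)benzaldehyde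
Product: 17 methyl 4-{[(2S,3R)-1-[(S)-4-benzyl-2-oxooxazolidin-3-yl]-3-[3,5-dimethoxy-4-(triisopropylsilyloxy)phenyl]-3-hydroxy-1-oxopropan-2-yl]oxy}-3,5-dimethoxybenzoate
Conditions: Bu2BOTf, Et3N, CH2Cl2, −78 → 0 °C; 11, −78 → 0 °C; pH 7 buffer, MeOH, H2O2
Reagents that add atoms: none
Why: Evans syn glycolate aldol through the Z boron enolate and a Zimmerman–Traxler chair, with the aldehyde approaching anti to the benzyl group of the (S)-auxiliary, should set C8'' (2S in 17) and C7'' (3R) in the syn relationship that corresponds to the threo 7''R,8''R side chain.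

Step 10
Reactants: 17 syn glycolate aldol adduct
Product: 18 methyl 4-{[(1R,2R)-1-[3,5-dimethoxy-4-(triisopropylsilyloxy)phenyl]-1,3-dihydroxypropan-2-yl]oxy}-3,5-dimethoxybenzoate
Conditions: NaBH4, THF/H2O, 0 °C → rt
Reagents that add atoms: none
Why: NaBH4 reduces the activated exocyclic imide carbonyl to the primary alcohol (reductive removal of the auxiliary) while the electron-rich aryl methyl ester is inert.

Step 11
Reactants: 18 1,3-diol
Product: 19 methyl 4-{[(1R,2R)-1,3-bis(tert-butyldimethylsilyloxy)-1-[3,5-dimethoxy-4-(triisopropylsilyloxy)phenyl]propan-2-yl]oxy}-3,5-dimethoxybenzoate (Syr*–CO2Me)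
Conditions: TBSOTf, 2,6-lutidine, CH2Cl2, −78 → 0 °C
Reagents that add atoms: tert-butyldimethylsilyl triflate CC(C)(C)[Si](C)(C)OS(=O)(=O)C(F)(F)F
Why: The silyl triflate with a hindered pyridine base silylates both the primary and the hindered benzylic secondary hydroxyl (silyl ether protection).

Step 12
Reactants: 19 Syr*–CO2Me
Product: 20 benzylic alcohol Syr*–CH2OH
Conditions: i-Bu2AlH, CH2Cl2, −78 → −20 °C; aq KNaC4H4O6
Reagents that add atoms: none
Why: i-Bu2AlH reduces the benzoate ester to the benzylic alcohol at low temperature without touching the silyl ethers.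

Step 13
Reactants: 20 Syr*–CH2OH
Product: 21 trichloroacetimidate Syr*–CH2OC(=NH)CCl3
Conditions: Cl3CCN, DBU (cat.), CH2Cl2, 0 °C; used crude
Reagents that add atoms: trichloroacetonitrile N#CC(Cl)(Cl)Cl
Why: Base-catalysed addition of the benzylic alkoxide to the nitrile gives the imidate (trichloroacetimidate formation).

Step 14
Reactants: 9 (4S,5R)-4-(hydroxymethyl)-5-G-dihydrofuran-2(3H)-one; 21 Syr*–CH2OC(=NH)CCl3
Product: 22 (4S,5R)-5-G-4-[(Syr*-methoxy)methyl]dihydrofuran-2(3H)-one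
Conditions: TfOH (5 mol %), 4 Å MS, CH2Cl2, −40 → 0 °C
Reagents that add atoms: none
Why: Acid-catalysed trichloroacetimidate benzylation, in which the protonated imidate ionises to a trialkoxy-stabilised benzylic cation that the primary hydroxyl of 9 captures; the non-basic medium avoids lactone migration and the catalytic anhydrous acid at low temperature should spare the silyl ethers.

Step 15
Reactants: 22 lactone ether
Product: 24 (4S,5R)-3-diazo-5-G-4-[(Syr*-methoxy)methyl]dihydrofuran-2(3H)-one, via α-trifluoroacetyl lactone 23 (not isolated)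
Conditions: LiN(SiMe3)2, THF, −78 °C; CF3CO2CH2CF3; cold 5% aq HCl; crude 23 with 4-AcNHC6H4SO2N3, Et3N, H2O, MeCN, rt
Reagents that add atoms: 4-acetamidobenzenesulfonyl azide CC(=O)Nc1ccc(cc1)S(=O)(=O)N=[N+]=[N-]; 2,2,2-trifluoroethyl trifluoroacetate O=C(OCC(F)(F)F)C(F)(F)F (its atoms stay only in 23)
Why: Detrifluoroacetylative (Regitz-type) diazo transfer, in which the C8' lithium enolate is trifluoroacetylated and the activated 1,3-dicarbonyl then attacks the sulfonyl azide and loses the trifluoroacetyl group to the sulfonamide, leaving C7 and C8 untouched.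

Step 16
Reactants: 24 α-diazo lactone
Product: 25 (3R,3aS,6S,6aR)-3-G-6-Syr*-tetrahydro-1H,3H-furo[3,4-c]furan-1-one (7R,8S,7'S,8'R; endo Syr*, exo G)
Conditions: Rh2(OAc)4 (2 mol %), CH2Cl2, reflux, slow addition of 24
Reagents that add atoms: none
Why: Rh2(OAc)4 extrudes N2 from 24 to give an electrophilic divalent rhodium carbenoid at C8', which inserts into a C7'–H bond of the syringylmethyl ether through a concerted, asynchronous three-centre transition state (hydride-like C–H transfer together with C7'–C8' bond formation). The closest known reaction type is the dirhodium-catalysed intramolecular 1,5 C–H insertion of α-diazo-γ-butyrolactones into benzylic ether C–H bonds to give endo,exo-furofuranones. Ring B closes as a five-membered ring by 1,5-insertion (carbenoid carbon C8' as atom 1, C7' as atom 5) through a five-membered, chair-like cyclic transition state. C8' is controlled by the existing C8 stereocentre, because the short C9–O tether can reach the carbenoid only from the face of lactone ring A that carries C9, which forces the cis ring fusion; C7' is controlled by the preference of the syringyl group for the pseudo-equatorial position of that transition state, which places it on the concave (endo) face. The step needs 1,5-insertion to win over 1,2-hydride shift from C8, addition to the arene and oxonium ylide formation, and this should be secured by lone-pair activation of the ether α-C–H bond, the electron-rich arene and the low stationary concentration of 24.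

Step 17
Reactants: 25 furofuranone
Product: 26 (7R,8S,7'S,8'S)-diol: (R)-G-[(3S,4S,5S)-4-(hydroxymethyl)-5-Syr*-tetrahydrofuran-3-yl]methanol
Conditions: LiAlH4, THF, 0 °C; Na2SO4·10H2O
Reagents that add atoms: none
Why: LiAlH4 reduces the lactone to the primary C9' alcohol and the benzylic C7 alcohol without breaking any bond at a stereocentre.

Step 18
Reactants: 26 diol
Product: 28 tetrasilylated target (7R,8S,7'S,8'S)-7-G-7'-Syr*-furofuran, via primary mesylate 27 (not isolated)
Conditions: MsCl (1.1 equiv), pyridine, CH2Cl2, 0 → 40 °C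
Reagents that add atoms: methanesulfonyl chloride CS(=O)(=O)Cl (its atoms stay only in 27)
Why: Selective sulfonylation of the primary C9' hydroxyl followed by intramolecular Williamson etherification (5-exo-tet) by the C7 hydroxyl re-forms ring A by substitution at C9', so C7 keeps its configuration and the guaiacyl group stays exo.

Step 19
Reactants: 28 tetrasilylated target
Product: 29 CNP0317965.1 (target)
Conditions: Bu4NF, AcOH, THF, 0 °C → rt
Reagents that add atoms: none
Why: Fluoride-mediated desilylation cleaves the two aryl and two alkyl silyl ethers, and the acetic acid buffer keeps the phenoxides and the acid- and base-sensitive endo benzylic ether from epimerising.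

**Compound list**
1 | vanillin | COc1cc(C=O)ccc1O | starting material
2 | 3-methoxy-4-(triisopropylsilyloxy)benzaldehyde | COc1cc(C=O)ccc1O[Si](C(C)C)(C(C)C)C(C)C | intermediate
3 | (R)-4-benzyl-2-oxazolidinone | O=C1OC[C@@H](Cc2ccccc2)N1 | starting material
4 | methyl 4-chloro-4-oxobutanoate | COC(=O)CCC(Cl)=O | starting material
5 | methyl 4-[(R)-4-benzyl-2-oxooxazolidin-3-yl]-4-oxobutanoate | O=C1OC[C@@H](Cc2ccccc2)N1C(=O)CCC(=O)OC | intermediate
6 | methyl (3R,4R)-3-[(R)-4-benzyl-2-oxooxazolidine-3-carbonyl]-4-hydroxy-4-[3-methoxy-4-(triisopropylsilyloxy)phenyl]butanoate (syn aldol) | COc1cc([C@H](O)[C@@H](CC(=O)OC)C(=O)N2C(=O)OC[C@H]2Cc3ccccc3)ccc1O[Si](C(C)C)(C(C)C)C(C)C | intermediate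
7 | (R)-4-benzyl-3-{(2R,3R)-2-[3-methoxy-4-(triisopropylsilyloxy)phenyl]-5-oxotetrahydrofuran-3-carbonyl}oxazolidin-2-one | COc1cc([C@@H]2OC(=O)C[C@H]2C(=O)N3C(=O)OC[C@H]3Cc4ccccc4)ccc1O[Si](C(C)C)(C(C)C)C(C)C | intermediate
8 | (2R,3R)-2-[3-methoxy-4-(triisopropylsilyloxy)phenyl]-5-oxotetrahydrofuran-3-carboxylic acid | COc1cc([C@@H]2OC(=O)C[C@H]2C(=O)O)ccc1O[Si](C(C)C)(C(C)C)C(C)C | intermediate
9 | (4S,5R)-4-(hydroxymethyl)-5-[3-methoxy-4-(triisopropylsilyloxy)phenyl]dihydrofuran-2(3H)-one | COc1cc([C@@H]2OC(=O)C[C@H]2CO)ccc1O[Si](C(C)C)(C(C)C)C(C)C | intermediate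
10 | syringaldehyde | COc1cc(C=O)cc(OC)c1O | starting material
11 | 3,5-dimethoxy-4-(triisopropylsilyloxy)benzaldehyde | COc1cc(C=O)cc(OC)c1O[Si](C(C)C)(C(C)C)C(C)C | intermediate
12 | (S)-4-benzyl-2-oxazolidinone | O=C1OC[C@H](Cc2ccccc2)N1 | starting material
13 | bromoacetyl bromide | BrCC(Br)=O | starting material
14 | (S)-4-benzyl-3-(2-bromoacetyl)oxazolidin-2-one | O=C1OC[C@H](Cc2ccccc2)N1C(=O)CBr | intermediate
15 | methyl syringate | COC(=O)c1cc(OC)c(O)c(OC)c1 | starting material
16 | methyl 4-{2-[(S)-4-benzyl-2-oxooxazolidin-3-yl]-2-oxoethoxy}-3,5-dimethoxybenzoate | COC(=O)c1cc(OC)c(OCC(=O)N2C(=O)OC[C@@H]2Cc3ccccc3)c(OC)c1 | intermediate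
17 | methyl 4-{[(2S,3R)-1-[(S)-4-benzyl-2-oxooxazolidin-3-yl]-3-[3,5-dimethoxy-4-(triisopropylsilyloxy)phenyl]-3-hydroxy-1-oxopropan-2-yl]oxy}-3,5-dimethoxybenzoate | COC(=O)c1cc(OC)c(O[C@H](C(=O)N2C(=O)OC[C@@H]2Cc3ccccc3)[C@H](O)c4cc(OC)c(O[Si](C(C)C)(C(C)C)C(C)C)c(OC)c4)c(OC)c1 | intermediate
18 | methyl 4-{[(1R,2R)-1-[3,5-dimethoxy-4-(triisopropylsilyloxy)phenyl]-1,3-dihydroxypropan-2-yl]oxy}-3,5-dimethoxybenzoate | COC(=O)c1cc(OC)c(O[C@H](CO)[C@H](O)c2cc(OC)c(O[Si](C(C)C)(C(C)C)C(C)C)c(OC)c2)c(OC)c1 | intermediate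
19 | methyl 4-{[(1R,2R)-1,3-bis(tert-butyldimethylsilyloxy)-1-[3,5-dimethoxy-4-(triisopropylsilyloxy)phenyl]propan-2-yl]oxy}-3,5-dimethoxybenzoate (Syr*–CO2Me) | COC(=O)c1cc(OC)c(O[C@H](CO[Si](C)(C)C(C)(C)C)[C@H](O[Si](C)(C)C(C)(C)C)c2cc(OC)c(O[Si](C(C)C)(C(C)C)C(C)C)c(OC)c2)c(OC)c1 | intermediate
20 | Syr*–CH2OH (benzylic alcohol from 19) | OCc1cc(OC)c(O[C@H](CO[Si](C)(C)C(C)(C)C)[C@H](O[Si](C)(C)C(C)(C)C)c2cc(OC)c(O[Si](C(C)C)(C(C)C)C(C)C)c(OC)c2)c(OC)c1 | intermediate
21 | Syr*–CH2 2,2,2-trichloroacetimidate | N=C(OCc1cc(OC)c(O[C@H](CO[Si](C)(C)C(C)(C)C)[C@H](O[Si](C)(C)C(C)(C)C)c2cc(OC)c(O[Si](C(C)C)(C(C)C)C(C)C)c(OC)c2)c(OC)c1)C(Cl)(Cl)Cl | intermediate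
22 | (4S,5R)-5-G-4-[(Syr*-methoxy)methyl]dihydrofuran-2(3H)-one | COc1cc([C@@H]2OC(=O)C[C@H]2COCc3cc(OC)c(O[C@H](CO[Si](C)(C)C(C)(C)C)[C@H](O[Si](C)(C)C(C)(C)C)c4cc(OC)c(O[Si](C(C)C)(C(C)C)C(C)C)c(OC)c4)c(OC)c3)ccc1O[Si](C(C)C)(C(C)C)C(C)C | intermediate
23 | (4S,5R)-5-G-4-[(Syr*-methoxy)methyl]-3-(trifluoroacetyl)dihydrofuran-2(3H)-one (C3 epimers/enol) | COc1cc([C@@H]2OC(=O)C(C(=O)C(F)(F)F)[C@H]2COCc3cc(OC)c(O[C@H](CO[Si](C)(C)C(C)(C)C)[C@H](O[Si](C)(C)C(C)(C)C)c4cc(OC)c(O[Si](C(C)C)(C(C)C)C(C)C)c(OC)c4)c(OC)c3)ccc1O[Si](C(C)C)(C(C)C)C(C)C | intermediate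
24 | (4S,5R)-3-diazo-5-G-4-[(Syr*-methoxy)methyl]dihydrofuran-2(3H)-one | COc1cc([C@@H]2OC(=O)C(=[N+]=[N-])[C@H]2COCc3cc(OC)c(O[C@H](CO[Si](C)(C)C(C)(C)C)[C@H](O[Si](C)(C)C(C)(C)C)c4cc(OC)c(O[Si](C(C)C)(C(C)C)C(C)C)c(OC)c4)c(OC)c3)ccc1O[Si](C(C)C)(C(C)C)C(C)C | intermediate
25 | (3R,3aS,6S,6aR)-3-G-6-Syr*-tetrahydro-1H,3H-furo[3,4-c]furan-1-one | COc1cc([C@@H]2OC(=O)[C@@H]3[C@H]2CO[C@@H]3c4cc(OC)c(O[C@H](CO[Si](C)(C)C(C)(C)C)[C@H](O[Si](C)(C)C(C)(C)C)c5cc(OC)c(O[Si](C(C)C)(C(C)C)C(C)C)c(OC)c5)c(OC)c4)ccc1O[Si](C(C)C)(C(C)C)C(C)C | intermediate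
26 | (R)-G-[(3S,4S,5S)-4-(hydroxymethyl)-5-Syr*-tetrahydrofuran-3-yl]methanol | COc1cc([C@H](O)[C@@H]2CO[C@H](c3cc(OC)c(O[C@H](CO[Si](C)(C)C(C)(C)C)[C@H](O[Si](C)(C)C(C)(C)C)c4cc(OC)c(O[Si](C(C)C)(C(C)C)C(C)C)c(OC)c4)c(OC)c3)[C@@H]2CO)ccc1O[Si](C(C)C)(C(C)C)C(C)C | intermediate
27 | primary C9' methanesulfonate of 26 | COc1cc([C@H](O)[C@@H]2CO[C@H](c3cc(OC)c(O[C@H](CO[Si](C)(C)C(C)(C)C)[C@H](O[Si](C)(C)C(C)(C)C)c4cc(OC)c(O[Si](C(C)C)(C(C)C)C(C)C)c(OC)c4)c(OC)c3)[C@@H]2COS(C)(=O)=O)ccc1O[Si](C(C)C)(C(C)C)C(C)C | intermediate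
28 | tetrasilylated target: (7R,8S,7'S,8'S)-7-G-7'-Syr*-7,9':7',9-diepoxylignane | COc1cc([C@@H]2OC[C@@H]3[C@H]2CO[C@@H]3c4cc(OC)c(O[C@H](CO[Si](C)(C)C(C)(C)C)[C@H](O[Si](C)(C)C(C)(C)C)c5cc(OC)c(O[Si](C(C)C)(C(C)C)C(C)C)c(OC)c5)c(OC)c4)ccc1O[Si](C(C)C)(C(C)C)C(C)C | intermediate
29 | CNP0317965.1 | COc1cc([C@@H]2OC[C@@H]3[C@H]2CO[C@@H]3c2cc(OC)c(O[C@H](CO)[C@H](O)c3cc(OC)c(O)c(OC)c3)c(OC)c2)ccc1O | target

**Step count**
Total: 19 steps. Longest linear sequence: 13 steps (steps 7–19).

**Steps most likely to fail**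

Step 16 (carbenoid C–H insertion). The carbenoid may be consumed by 1,2-hydride migration from C8, by addition to the electron-rich syringyl ring or by dimerisation, or the insertion may show poor facial discrimination at C7'. The fallback closes ring B by C–O instead of C–C bond formation; it sets out from 9 and 20 and comes back to the route at 28. DBU in CH2Cl2 moves the lactone of 9 onto the primary oxygen and should give (S)-4-{(R)-hydroxy[3-methoxy-4-(triisopropylsilyloxy)phenyl]methyl}dihydrofuran-2(3H)-one F1, which is silylated (Et3SiCl, imidazole) to its triethylsilyl ether F2. Oxidation of 20 with MnO2 gives the aldehyde Syr*–CHO F3. The lithium enolate of F2 (LiN(i-Pr)2, THF, −78 °C) should add to F3 on the lactone face opposite to the C8 substituent and, through the chair transition state of the ring-locked E enolate, with anti selectivity, giving the aldol adduct F4 with the C8' and C7' configurations of the target. LiAlH4 opens the lactone to the triol F5, PPTS in MeOH removes the triethylsilyl group to give the tetraol F6, and MsCl in pyridine converts the two primary hydroxyls into the bis-mesylate F7. In F7 the benzylic hydroxyls displace the mesylates at C9 and C9' with retention at C7' and C7, closing rings B and A to give 28.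

Step 14 (imidate etherification). The benzylic cation from 21 may be lost to Friedel–Crafts attack on the electron-rich rings or to rearrangement into the trichloroacetamide, and the acid may ionise the benzylic lactone oxygen or a benzylic silyl ether. The fallback sets out from 20 and 9 and comes back at 22. An Appel reaction (CBr4, PPh3, CH2Cl2, 0 °C) converts 20 into the benzylic bromide Syr*–CH2Br F8, which alkylates 9 under AgOTf and 2,6-di-tert-butyl-4-methylpyridine in CH2Cl2 at −40 → 0 °C (halide abstraction in a buffered medium free of both Brønsted acid and alkoxide), giving 22.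

Step 4 (hydrolytic removal of the auxiliary). Hydroxide or hydroperoxide may cleave the aryl silyl ether, open the lactone with subsequent retro-aldol loss of the aldehyde, or attack the endocyclic carbamate carbonyl. The fallback sets out from 7 and comes back at 9, skipping 8: reductive removal of the auxiliary with NaBH4 in THF/H2O at 0 °C reduces the exocyclic imide carbonyl directly to the C9 alcohol and leaves the lactone, and is kept short and cold so that the lactone does not migrate.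

**Further compounds**
F1 | step 16 | (S)-4-{(R)-hydroxy[3-methoxy-4-(triisopropylsilyloxy)phenyl]methyl}dihydrofuran-2(3H)-one | COc1cc([C@H](O)[C@@H]2COC(=O)C2)ccc1O[Si](C(C)C)(C(C)C)C(C)C
F2 | step 16 | triethylsilyl ether of F1 | COc1cc([C@H](O[Si](CC)(CC)CC)[C@@H]2COC(=O)C2)ccc1O[Si](C(C)C)(C(C)C)C(C)C
F3 | step 16 | Syr*–CHO | O=Cc1cc(OC)c(O[C@H](CO[Si](C)(C)C(C)(C)C)[C@H](O[Si](C)(C)C(C)(C)C)c2cc(OC)c(O[Si](C(C)C)(C(C)C)C(C)C)c(OC)c2)c(OC)c1
F4 | step 16 | anti aldol adduct of F2 and F3 (C8' trans to C8 substituent) | COc1cc([C@H](O[Si](CC)(CC)CC)[C@@H]2COC(=O)[C@H]2[C@H](O)c3cc(OC)c(O[C@H](CO[Si](C)(C)C(C)(C)C)[C@H](O[Si](C)(C)C(C)(C)C)c4cc(OC)c(O[Si](C(C)C)(C(C)C)C(C)C)c(OC)c4)c(OC)c3)ccc1O[Si](C(C)C)(C(C)C)C(C)C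
F5 | step 16 | triol from F4 (C7 triethylsilyl ether) | COc1cc([C@H](O[Si](CC)(CC)CC)[C@H](CO)[C@@H](CO)[C@H](O)c3cc(OC)c(O[C@H](CO[Si](C)(C)C(C)(C)C)[C@H](O[Si](C)(C)C(C)(C)C)c4cc(OC)c(O[Si](C(C)C)(C(C)C)C(C)C)c(OC)c4)c(OC)c3)ccc1O[Si](C(C)C)(C(C)C)C(C)C
F6 | step 16 | tetraol from F5 | COc1cc([C@H](O)[C@H](CO)[C@@H](CO)[C@H](O)c3cc(OC)c(O[C@H](CO[Si](C)(C)C(C)(C)C)[C@H](O[Si](C)(C)C(C)(C)C)c4cc(OC)c(O[Si](C(C)C)(C(C)C)C(C)C)c(OC)c4)c(OC)c3)ccc1O[Si](C(C)C)(C(C)C)C(C)C
F7 | step 16 | bis(primary methanesulfonate) of F6 | COc1cc([C@H](O)[C@H](COS(C)(=O)=O)[C@@H](COS(C)(=O)=O)[C@H](O)c3cc(OC)c(O[C@H](CO[Si](C)(C)C(C)(C)C)[C@H](O[Si](C)(C)C(C)(C)C)c4cc(OC)c(O[Si](C(C)C)(C(C)C)C(C)C)c(OC)c4)c(OC)c3)ccc1O[Si](C(C)C)(C(C)C)C(C)C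
F8 | step 14 | Syr*–CH2Br | BrCc1cc(OC)c(O[C@H](CO[Si](C)(C)C(C)(C)C)[C@H](O[Si](C)(C)C(C)(C)C)c2cc(OC)c(O[Si](C(C)C)(C(C)C)C(C)C)c(OC)c2)c(OC)c1
F0 | step 4 | none | none
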